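**Early times.** At early times each flask makes intermediate from starting material, while gas dissolves as coupling partner, which then turns intermediate into product.

common to all: starting material 0.10 M; gas 33 mM (held); time 15 min

| charge | temperature |
|---|---|
| spring | 10 °C |
| winter | −15 °C |
| noon | 60 °C |
| autumn | 35 °C |

    coupling partner + intermediate → product (k1 = 5.0 L mol⁻¹ min⁻¹, Ea1 = 56.0 kJ mol⁻¹)
    gas ⇌ coupling partner, rate k2*(csat - [coupling partner]) (k2 = 7.4 min⁻¹, csat = 33 mM)
    starting material → intermediate (k3 = 0.19 min⁻¹, Ea3 = 97.0 kJ mol⁻¹)
    (constants at 60 °C)

- at the start none of coupling partner is dissolved
- at 60 °C the constants are as listed, elsewhere as the activation energies make them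

1. the best flask by amount of intermediate, in percent of the starting material charged; "all alike" if 1.5 percentage points covers them all (spring / winter / noon / autumn / all alike)
2. amount of intermediate at the end, in percent of the starting material charged, spring
3. amount of intermediate at the end, in percent of the starting material charged, winter
4. amount of intermediate at the end, in percent of the starting material charged, noon
5. amount of intermediate at the end, in percent of the starting material charged, autumn

**Starting rate.** I reckoned noon by hand, since its constants stand as listed. In noon the rate of making began at 0.0190 M min⁻¹, the making constant 0.19 min⁻¹ times [starting material]. Held for 15 min, that rate comes to 285% of the charge, more than the charge itself, so slowing had to dominate the noon flask.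

**Two slowings.** In noon the making rate itself fades as starting material is spent, by a factor of 0.0578 at the end. Coupling partner reached its saturation 33 mM with a lag of 0.135 min, far shorter than the 5.26 min of the making step, so in noon I used up intermediate pseudo-first-order, with the using constant 0.165 min⁻¹. The two constants gave 0.177 min⁻¹, which I called the mean drain, half the sum of the making and using constants. In noon, half their difference times the time was 0.187, smaller than 1, so the two-step solution stays close to a simple rule: the unslowed share times e to the minus mean drain times time. With that accumulated factor I put noon at 19.9%.

**The forecast.** The forecast named noon as best, with 20.5% there, autumn 12.1%, spring 0.57% and winter 0.011%. For noon it said “partner depletion of 1–2.5% adds about 0.5 points”, and my figure stood lower than its figure.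

**The result.** The simulation gave noon as best, with 20.6% there, autumn 12.1%, spring 0.566% and winter 0.0108%. My noon figure fell 0.70 percentage points short of the noon reading, and coupling partner in noon read 0.0322 M at 7.50 min against the saturation of 33 mM. The same noon flask read at 25 min takes the same mean drain of 0.177 min⁻¹, and the rule gives 5.62% for it; that flask held 5.88% of intermediate.

The constants used here are those of an exercise; no experiment stands behind them.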